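The larch run ended at 16.60 mM of target after 24 min, the maple run at 7.98 mM, and two chemists, Tom and Vera, read that pair differently.

| setting | larch | maple | ash |
|---|---|---|---|
| substrate | 50.0 mM | 25.0 mM | 14.0 mM |
| partner | 100 mM | 100 mM | 100 mM |
| time |  |  | 24 min |

| run | time / min | [target] / mM |
|---|---|---|
| larch run | 3.4 | 2.86 |
| larch run | 6.9 | 7.36 |
| larch run | 10 | 10.71 |
| larch run | 14 | 13.67 |
| larch run | 17 | 15.02 |
| larch run | 21 | 16.33 |
| larch run | 24 | 16.60 |
| maple run | 3.4 | 1.25 |
| maple run | 6.9 | 3.59 |
| maple run | 10 | 4.88 |
| maple run | 14 | 6.46 |
| maple run | 17 | 7.23 |
| maple run | 21 | 7.46 |
| maple run | 24 | 7.98 |

(scatter of a reading: 0.2 mM)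

- the exponent of [substrate] in the starting rate at the charge of the larch run (at the point where two percent of the substrate have become target) (one fixed amount of target, the same in the runs compared)
- target in the ash run at 24 min, as a share of the substrate charged

- Overall: substrate + partner -> target.
- Constant volume, constant temperature.
- A reading of a species includes what of it is bound.
- An order is taken over about fifteen percent of the charge, up and down.

At the blackboard they first agree on a number. The logarithm of the ratio of those two last readings, over the logarithm of the charge ratio, gives 1.06, give or take 0.0401 from the scatter. Call it the clock order: the exponent of the charge in c(target) read at one fixed time.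

Tom takes this as plain order one. In the larch run, partner stands at twice the substrate, and he treats the reaction as pseudo-first-order in substrate. So his exponent in the starting rate is one, and the ash run should repeat the share of the maple run, 31.9%.

Vera, who made the forecast, looks at the early readings, which start with a lag. A fixed amount of target, she argues, is “reached later in a smaller run, further up the rate rise”, so the exponent at fixed target comes out lower than the clock order. The forecast says 0.8, between 0.55 and 1.1, and 31% for the ash run, between 28% and 34%.

My own reckoning carries the clock order from the maple charge down to the ash charge and gives 30.9%, a little under the maple share.

The flask gives an exponent of 0.79 and 30.4% for the ash run, inside both ranges of the forecast.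

    substrate → intermediate (0.7380 /min)
    intermediate + partner → target (4.872 /M/min)
    intermediate → side product (0.1776 /min)
    substrate + partner ⇌ idle substrate-reagent adduct, settled at all times (167.0 /M)
    2 partner → lost reagent (3.258 /M/min)

At equal target the maple run goes at 0.58 of the larch rate, so Tom's exponent of one fails there; his view comes close at equal share, where a quarter of the charge is reached at 11.9 min in the larch run and 12.7 min in the maple run. The clock order from the last maple reading to the ash result comes to 1.08. The ash share stays low because the binding into idle substrate-reagent adduct and the loss of partner to lost reagent act together: the ash run without the binding gives 45.0%, and without the loss it gives 45.9%.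

The readings were computed for an exercise.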